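**Retrosynthetic overview**
1. Numbering used throughout (germacranolide): C1 ketone, C10 (bears the exocyclic methylene C14), C9, C8 (OAc), C7=C11 butenolide alkene (C13H2OAc on C11), C12 lactone carbonyl, C6 (lactone CH–O), C5=C4 (C15 methyl on C4), C3, C2.
2. Target 20 ⇐ diol 19 ⇐ hydroxy enone 18 (acetylation, desilylation).
3. Key disconnection C1–C10: 18 ⇐ nine-membered lactone 15, in which C1 is stored as an ester on O8; a C10 vinyl anion takes C1 from O8 (ring expansion 9 → 10 by O→C acyl transfer). Enabling feature: O8 is γ to the C1 ketone (O8–C8–C9–C10–C1, five-membered transition state), and the butenolide fused at C6–C7 holds C6 and C8 side by side, so the lactone ring O8–C1–C2–C3–C4=C5–C6–C7–C8 is small enough to enforce the Z C4=C5 alkene.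
4. 15 ⇐ ring-closing metathesis of ester 14 ⇐ C8 alcohol 12 + acid 13; 12 ⇐ 2-bromoallylboration of aldehyde 10 (C8–C9 bond).
5. 10 ⇐ 7 (ozonolysis); 7 ⇐ ynoate 3 + alkenylcopper + CH2O; 3 ⇐ acrolein + methyl propiolate. Ring order: butenolide, then nine-membered lactone (temporary), then ten-membered carbocycle.

Key step: step 8

Remark: boronate 11 is taken as a purchasable reagent (otherwise one step from 2,3-dibromopropene and bis(pinacolato)diboron).

**Step 1**
Reactants: 1 acrolein; 2 methyl propiolate
Product: 3 methyl (4R)-4-hydroxyhex-5-en-2-ynoate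
Conditions: Me2Zn (3 equiv), ProPhenol ligand (10 mol%, the enantiomer that directs alkynyl transfer to the Si face; the (S,S)-ligand is expected), Ph3P=O (20 mol%), toluene, 4 °C; aq. NH4Cl
Reagents that add atoms: none
Why: Catalytic asymmetric alkynylation (1,2-addition of a zinc alkynylide held in the dinuclear zinc–ProPhenol pocket) of the enal; Si-face attack sets C6 as R under catalyst control.

**Step 2**
Reactants: 3 methyl (4R)-4-hydroxyhex-5-en-2-ynoate; 4 (2-methylprop-1-en-1-yl)magnesium bromide; 5 formaldehyde
Product: 7 (5R)-5-ethenyl-3-(hydroxymethyl)-4-(2-methylprop-1-en-1-yl)furan-2(5H)-one, via open-chain Z-dihydroxy ester 6 (not isolated)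
Conditions: 3 + 4 (1.05 equiv), THF, −78 °C; then Me2C=CHCu·MgBr2 preformed from 4 (1.5 equiv) and CuBr·SMe2 (1.5 equiv), −78 → −50 °C; CH2O gas (cracked paraformaldehyde), −78 → −40 °C; aq. NH4Cl/AcOH, 0 °C → rt
Reagents that add atoms: none
Why: syn-Carbocupration of the ynoate (alkenyl group to C7, copper to C11) followed by aldol capture of the C11–copper species by formaldehyde with retention should give Z-ester 6, whose C6 hydroxyl is cis to the ester and lactonises on acidic work-up (tandem conjugate addition–aldol–lactonisation); C6 is carried through unchanged.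

**Step 3**
Reactants: 7 (5R)-5-ethenyl-3-(hydroxymethyl)-4-(2-methylprop-1-en-1-yl)furan-2(5H)-one
Product: 8 (5R)-3-({[tert-butyl(dimethyl)silyl]oxy}methyl)-5-ethenyl-4-(2-methylprop-1-en-1-yl)furan-2(5H)-one
Conditions: TBSCl, imidazole, CH2Cl2, 0 °C → rt
Reagents that add atoms: tert-butyldimethylsilyl chloride, CC(C)(C)[Si](C)(C)Cl
Why: Standard silylation of the primary allylic alcohol, which keeps O13 from forming a lactol with the C8 aldehyde made next and is inert to ozone, the boronate and t-BuLi.

**Step 4**
Reactants: 8 (5R)-3-({[tert-butyl(dimethyl)silyl]oxy}methyl)-5-ethenyl-4-(2-methylprop-1-en-1-yl)furan-2(5H)-one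
Product: 10 (2R)-4-({[tert-butyl(dimethyl)silyl]oxy}methyl)-2-ethenyl-5-oxo-2,5-dihydrofuran-3-carbaldehyde, via trioxolane 9 (not isolated)
Conditions: O3, CH2Cl2, −78 °C, Sudan Red 7B as end-point indicator; then Me2S, −78 °C → rt
Reagents that add atoms: ozone, [O-][O+]=O
Why: Ozonolysis with reductive work-up; the electron-rich trisubstituted C8=C9 alkene should react far faster than the monosubstituted C6 vinyl group (deactivated by the allylic lactone oxygen) and the electron-poor tetrasubstituted butenolide alkene, and the dye end-point limits ozone to one equivalent.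

**Step 5**
Reactants: 10 (2R)-4-({[tert-butyl(dimethyl)silyl]oxy}methyl)-2-ethenyl-5-oxo-2,5-dihydrofuran-3-carbaldehyde; 11 2-(2-bromoprop-2-en-1-yl)-4,4,5,5-tetramethyl-1,3,2-dioxaborolane
Product: 12 (5R)-4-[(1S)-3-bromo-1-hydroxybut-3-en-1-yl]-3-({[tert-butyl(dimethyl)silyl]oxy}methyl)-5-ethenylfuran-2(5H)-one
Conditions: (S)-TRIP [(S)-3,3′-bis(2,4,6-triisopropylphenyl)-1,1′-binaphthyl-2,2′-diyl hydrogen phosphate] (5 mol%), toluene, −30 °C; aqueous work-up
Reagents that add atoms: none
Why: Chiral phosphoric acid-catalysed allylboration through a closed chair transition state; the (S)-catalyst, antipode of the one that allylates aryl and alkenyl aldehydes on the Re face, should deliver the 2-bromoallyl group to the Si face of the C8 aldehyde and set C8 as S under catalyst control.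

**Step 6**
Reactants: 12 (5R)-4-[(1S)-3-bromo-1-hydroxybut-3-en-1-yl]-3-({[tert-butyl(dimethyl)silyl]oxy}methyl)-5-ethenylfuran-2(5H)-one; 13 4-methylpent-4-enoic acid
Product: 14 (1S)-3-bromo-1-[(2R)-4-({[tert-butyl(dimethyl)silyl]oxy}methyl)-2-ethenyl-5-oxo-2,5-dihydrofuran-3-yl]but-3-en-1-yl 4-methylpent-4-enoate
Conditions: EDC·HCl, DMAP (cat.), CH2Cl2, 0 °C → rt
Reagents that add atoms: none
Why: Steglich esterification of the secondary alcohol, which places C1–C4 and C15 on O8 as the tether used in the two ring-forming steps that follow; no stereocentre is touched.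

**Step 7**
Reactants: 14 (1S)-3-bromo-1-[(2R)-4-({[tert-butyl(dimethyl)silyl]oxy}methyl)-2-ethenyl-5-oxo-2,5-dihydrofuran-3-yl]but-3-en-1-yl 4-methylpent-4-enoate
Product: 15 8,1-lactone of (4Z,6R,8S)-10-bromo-13-[(tert-butyldimethylsilyl)oxy]-8-hydroxy-1,10-secogermacra-4,7(11),10(14)-trien-12,6-olid-1-oic acid (nine-membered lactone O8–C1–C2–C3–C4=C5–C6–C7–C8 fused at C6–C7 to the butenolide; 2-bromoallyl group on C8)
Conditions: second-generation Grubbs catalyst RuCl2(=CHPh)(PCy3)(H2IMes) (10 mol%), toluene (1 mM), 80 °C
Reagents that add atoms: none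
Why: Ring-closing metathesis between the C6 vinyl group and the 1,1-disubstituted alkene of the ester, helped by the planar butenolide that holds C6 and C8 on adjacent positions; in a nine-membered ring the C4=C5 alkene is expected to form only as the Z isomer, so the alkene geometry of the target is set here, while the 2-bromoalkene should stay a spectator.

**Step 8**
Reactants: 15 nine-membered lactone (as named in step 7)
Product: 18 (4Z,6R,8S)-13-[(tert-butyldimethylsilyl)oxy]-8-hydroxy-1-oxogermacra-4,7(11),10(14)-trien-12,6-olide, via vinyllithium 16 (not isolated), via bridged lithium hemiketal alkoxide 17 (not isolated)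
Conditions: t-BuLi (2.1 equiv), THF/Et2O/pentane 4:1:1, −110 °C, 10 min; then AcOH in THF, −110 → −20 °C
Reagents that add atoms: none
Why: Proposed new method: bromine–lithium exchange at C10 gives vinyllithium 16, whose carbanion lies four bonds from the lactone carbonyl (C10–C9–C8–O8–C1) and should add to C1 through a five-membered transition state to give bridged hemiketal alkoxide 17; scission of the C1–O8 bond of 17, driven by enone conjugation and loss of the bridged bicycle, leaves the C1 ketone on C10 and the C8 alkoxide, so the nine-membered lactone has become the ten-membered carbocycle. The closest known reaction types are the Parham-type halogen–lithium exchange/intramolecular acyl substitution of esters, the anionic 1,4-O→C acyl (homo-Fries) shift, and the SmI2-promoted intramolecular nucleophilic acyl substitution that expands iodoalkyl lactones to hydroxy ketones; a vinyllithium doing this on a medium-ring lactone to give a carbocycle has no close precedent. Ring closure: the oxolane of 17 forms by 5-exo-trig attack on C1=O and the ten-membered ring arises from it by fragmentation, so no medium-ring transition state is needed. No stereocentre is created in 18 (the hemiketal centre of 17 is transient and fixed by the bridge), and C6, C8 and the Z C4=C5 alkene are not touched. The step needs chemoselectivity for C1 over the butenolide carbonyl C12 and over deprotonation of the acidic C6–H: C12 is trans to C8 across C7=C11 and cannot be reached, the only other oxygen function is a silyl ether, and exchange plus five-ring addition at −110 °C followed by a cold acetic acid quench should outrun proton transfer.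

**Step 9**
Reactants: 18 (4Z,6R,8S)-13-[(tert-butyldimethylsilyl)oxy]-8-hydroxy-1-oxogermacra-4,7(11),10(14)-trien-12,6-olide
Product: 19 (4Z,6R,8S)-8,13-dihydroxy-1-oxogermacra-4,7(11),10(14)-trien-12,6-olide
Conditions: HF·pyridine, THF/pyridine, 0 °C
Reagents that add atoms: none
Why: Fluoride-mediated desilylation under buffered, weakly acidic conditions that should spare the exocyclic enone and the epimerisable C6–H.

**Step 10**
Reactants: 19 (4Z,6R,8S)-8,13-dihydroxy-1-oxogermacra-4,7(11),10(14)-trien-12,6-olide
Product: 20 (4Z,6R,8S)-8,13-diacetoxy-1-oxogermacra-4,7(11),10(14)-trien-12,6-olide (CNP0239761.1)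
Conditions: Ac2O, pyridine, DMAP (cat.), CH2Cl2, 0 °C
Reagents that add atoms: acetic anhydride, CC(=O)OC(C)=O
Why: DMAP-catalysed acetylation of the primary C13 and secondary C8 alcohols (any transannular hemiketal form equilibrates with the open hydroxy ketone, which is the form acylated); no stereocentre is touched.

**Compound list**
1 | acrolein (prop-2-enal) | C=CC=O | starting material
2 | methyl propiolate | C#CC(=O)OC | starting material
3 | methyl (4R)-4-hydroxyhex-5-en-2-ynoate | C=C[C@@H](O)C#CC(=O)OC | intermediate
4 | (2-methylprop-1-en-1-yl)magnesium bromide | CC(C)=C[Mg]Br | starting material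
5 | formaldehyde | C=O | starting material
6 | methyl (2Z)-2-(hydroxymethyl)-3-[(1R)-1-hydroxyprop-2-en-1-yl]-5-methylhexa-2,4-dienoate (not isolated) | COC(=O)/C(CO)=C(\[C@H](O)C=C)C=C(C)C | intermediate
7 | (5R)-5-ethenyl-3-(hydroxymethyl)-4-(2-methylprop-1-en-1-yl)furan-2(5H)-one | O=C1O[C@H](C=C)C(C=C(C)C)=C1CO | intermediate
8 | (5R)-3-({[tert-butyl(dimethyl)silyl]oxy}methyl)-5-ethenyl-4-(2-methylprop-1-en-1-yl)furan-2(5H)-one | O=C1O[C@H](C=C)C(C=C(C)C)=C1CO[Si](C)(C)C(C)(C)C | intermediate
9 | (5R)-3-({[tert-butyl(dimethyl)silyl]oxy}methyl)-4-(5,5-dimethyl-1,2,4-trioxolan-3-yl)-5-ethenylfuran-2(5H)-one (both epimers at the trioxolane carbon; not isolated) | O=C1O[C@H](C=C)C(C2OOC(C)(C)O2)=C1CO[Si](C)(C)C(C)(C)C | intermediate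
10 | (2R)-4-({[tert-butyl(dimethyl)silyl]oxy}methyl)-2-ethenyl-5-oxo-2,5-dihydrofuran-3-carbaldehyde | O=CC1=C(CO[Si](C)(C)C(C)(C)C)C(=O)O[C@@H]1C=C | intermediate
11 | 2-(2-bromoprop-2-en-1-yl)-4,4,5,5-tetramethyl-1,3,2-dioxaborolane | C=C(Br)CB1OC(C)(C)C(C)(C)O1 | starting material
12 | (5R)-4-[(1S)-3-bromo-1-hydroxybut-3-en-1-yl]-3-({[tert-butyl(dimethyl)silyl]oxy}methyl)-5-ethenylfuran-2(5H)-one | C=C(Br)C[C@H](O)C1=C(CO[Si](C)(C)C(C)(C)C)C(=O)O[C@@H]1C=C | intermediate
13 | 4-methylpent-4-enoic acid | C=C(C)CCC(=O)O | starting material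
14 | (1S)-3-bromo-1-[(2R)-4-({[tert-butyl(dimethyl)silyl]oxy}methyl)-2-ethenyl-5-oxo-2,5-dihydrofuran-3-yl]but-3-en-1-yl 4-methylpent-4-enoate | C=C(Br)C[C@H](OC(=O)CCC(C)=C)C1=C(CO[Si](C)(C)C(C)(C)C)C(=O)O[C@@H]1C=C | intermediate
15 | 8,1-lactone of (4Z,6R,8S)-10-bromo-13-[(tert-butyldimethylsilyl)oxy]-8-hydroxy-1,10-secogermacra-4,7(11),10(14)-trien-12,6-olid-1-oic acid | C=C(Br)C[C@@H]1OC(=O)CC/C(C)=C\[C@H]2OC(=O)C(CO[Si](C)(C)C(C)(C)C)=C12 | intermediate
16 | C10-lithio analogue of 15 (vinyllithium; not isolated) | C=C([Li])C[C@@H]1OC(=O)CC/C(C)=C\[C@H]2OC(=O)C(CO[Si](C)(C)C(C)(C)C)=C12 | intermediate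
17 | lithium alkoxide of the bridged hemiketal (C1 bonded to O8, C2, C10 and OLi; oxolane C1–O8–C8–C9–C10 inside the ten-membered ring; not isolated) | C=C1C[C@@H]2O[C@@]1(O[Li])CC/C(C)=C\[C@H]1OC(=O)C(CO[Si](C)(C)C(C)(C)C)=C12 | intermediate
18 | (4Z,6R,8S)-13-[(tert-butyldimethylsilyl)oxy]-8-hydroxy-1-oxogermacra-4,7(11),10(14)-trien-12,6-olide | C=C1C[C@H](O)C2=C(CO[Si](C)(C)C(C)(C)C)C(=O)O[C@@H]2/C=C(/C)CCC1=O | intermediate
19 | (4Z,6R,8S)-8,13-dihydroxy-1-oxogermacra-4,7(11),10(14)-trien-12,6-olide | C=C1C[C@H](O)C2=C(CO)C(=O)O[C@@H]2/C=C(/C)CCC1=O | intermediate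
20 | (4Z,6R,8S)-8,13-diacetoxy-1-oxogermacra-4,7(11),10(14)-trien-12,6-olide (CNP0239761.1) | C=C1C[C@H](OC(C)=O)C2=C(COC(C)=O)C(=O)O[C@@H]2/C=C(/C)CCC1=O | target

**Total step count:** 10
**Longest linear sequence:** 10 steps (from acrolein and methyl propiolate)

**Steps most likely to fail**

1. Step 8 (proposed new method). What may go wrong: proton transfer from the acidic C6–H to t-BuLi or to the vinyllithium, or addition of t-BuLi to a lactone carbonyl, may compete with bromine–lithium exchange, and the bridged hemiketal alkoxide may be slow to open. Fallback with known chemistry, setting out from lactone 15 and returning at 18: i-Bu2AlH (1.1 equiv, CH2Cl2, −78 °C) should reduce the saturated nine-membered lactone in preference to the conjugated, tetrasubstituted butenolide and give, after opening of the lactol, hydroxy aldehyde F1. An intramolecular Nozaki–Hiyama–Kishi reaction of the vinyl bromide with the aldehyde (CrCl2, NiCl2 (cat.), DMSO/THF, high dilution) should then form the same C1–C10 bond and give ten-membered allylic alcohol F2 as both C1 epimers. MnO2 in CH2Cl2 should oxidise the C1 carbinol, which is allylic to the electron-rich 1,1-disubstituted alkene, faster than the C8 carbinol on the electron-poor butenolide alkene, and so return to 18.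

2. Step 2. What may go wrong: slow capture of the C11–copper intermediate by formaldehyde, equilibration to the allenolate with loss of alkene geometry, and epimerisation at C6 if the lactone closes while the mixture is still basic. Fallback, setting out from 3 and returning at 7: the same carbocupration is quenched with iodine (I2, THF, −78 °C), a capture that is fast and proceeds with retention, and acidic work-up should give iodobutenolide F3. A Stille coupling of F3 with (tributylstannyl)methanol (Pd(PPh3)4, dioxane, 80 °C) should then install the hydroxymethyl group and return to 7.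

3. Step 7. What may go wrong: intermolecular metathesis at the C6 vinyl group (oligomerisation) may outrun closure of the nine-membered lactone, and the catalyst may be lost at the bromoalkene. Fallback by relay ring-closing metathesis, setting out from 12 and returning at 15: a Wittig reaction of levulinic acid with (hex-5-en-1-yl)triphenylphosphonium bromide (NaN(SiMe3)2, THF; alkene geometry irrelevant) should give relay acid F4. Esterification of 12 with F4 (EDC·HCl, DMAP) should give relay ester F5. With the same ruthenium catalyst the carbene should load at the remote terminal alkene of F5, expel cyclopentene and thereby be placed on C4, from where it can only close onto the C6 vinyl group to give 15.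

**Further compounds**
F1 | step 8 | (5R)-4-[(1S)-3-bromo-1-hydroxybut-3-en-1-yl]-3-({[tert-butyl(dimethyl)silyl]oxy}methyl)-5-[(1Z)-2-methyl-5-oxopent-1-en-1-yl]furan-2(5H)-one | C=C(Br)C[C@H](O)C1=C(CO[Si](C)(C)C(C)(C)C)C(=O)O[C@@H]1/C=C(/C)CCC=O
F2 | step 8 | (4Z,6R,8S)-13-[(tert-butyldimethylsilyl)oxy]-1,8-dihydroxygermacra-4,7(11),10(14)-trien-12,6-olide (both C1 epimers) | C=C1C[C@H](O)C2=C(CO[Si](C)(C)C(C)(C)C)C(=O)O[C@@H]2/C=C(/C)CCC1O
F3 | step 2 | (5R)-5-ethenyl-3-iodo-4-(2-methylprop-1-en-1-yl)furan-2(5H)-one | O=C1O[C@H](C=C)C(C=C(C)C)=C1I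
F4 | step 7 | 4-methyldeca-4,9-dienoic acid (E/Z mixture) | C=CCCCC=C(C)CCC(=O)O
F5 | step 7 | (1S)-3-bromo-1-[(2R)-4-({[tert-butyl(dimethyl)silyl]oxy}methyl)-2-ethenyl-5-oxo-2,5-dihydrofuran-3-yl]but-3-en-1-yl 4-methyldeca-4,9-dienoate | C=C(Br)C[C@H](OC(=O)CCC(C)=CCCCC=C)C1=C(CO[Si](C)(C)C(C)(C)C)C(=O)O[C@@H]1C=C
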